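## Structural features

The target is a briarane. Cyclohexane ring A (C1, C10–C14) is trans-fused through C1–C10 to the cyclodecene ring B (C1–C10), and a γ-lactone ring C (C7, C8, C17, C19, O) is cis-fused to ring B across C7–C8. There are eleven stereocentres: the contiguous row C14–C1–C10–C11–C12 on ring A (C1 quaternary, the C15 and C20 methyl groups both β), C2–C3 on ring B, and the cluster C7–C8–C9 with C17 around the lactone. C8 is a tertiary carbinol whose three carbon neighbours (C7, C9, C17) all bear oxygen; the 8,17-diol is trans on the lactone, with the 17-hydroxyl cis to C9 and the 8-hydroxyl cis to H7. The only alkene is the (5Z) trisubstituted C5=C6 bond in ring B, allylic to the lactone oxygen at C7; once present it rules out osmium tetroxide, peracids and ozone. Acetates at C2, C9, C12 and C14, a butanoate at C3 only, and two free tertiary hydroxyls make the molecule sensitive to base, acyl migration and hard nucleophiles. The real difficulty is the ten-membered ring with its trans fusion, the C7/C8/C9/C17 stereo-relay, and telling the C2 ester from the C3 ester. The feature exploited is that C2–C3 is the one bond of ring B joining two secondary carbinol carbons whose outer neighbours carry no heteroatom (C1 all-carbon quaternary, C4 methylene), whereas the other diol bond C8–C9 is flanked by oxygenated C7 and C17. A C2,C3-dialdehyde is therefore a clean substrate for ketyl coupling, and the resulting diol is sterically differentiated (C3–OH next to CH2, C2–OH neopentyl).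

## Logic of the disconnections

42 to 40: the acetyl–O2 and butanoyl–O3 bonds are cut. The two hydroxyls of 40 differ strongly in hindrance, so no protecting group is needed between them. The forward demand is butanoylation of O3 before O2, with the tertiary hydroxyls untouched.

40 to 39 (key): the C2–C3 bond is cut, giving two aldehyde carbons of like polarity. In one sentence, the ten-membered ring is closed last by reductive pinacol coupling of C2 and C3 in a seco-dialdehyde that already carries ring A, the Z-alkene and the finished dihydroxy lactone. Ring B and the stereocentres C2 and C3 disappear together, and 39 is an open chain hung on ring A. The forward step must reduce only the aldehydes and must control two new centres.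

39 to 37: the two aldehydes go back to silyl-protected primary alcohols (38, then 37), so both ends of the future bond travel through the route in one masked form and are released together.

37 to 36: the C17–CH3 bond is cut. A methyl nucleophile on a C17 ketone enters anti to C9 and syn to the 8-hydroxyl, which gives the trans 8,17-diol with no oxidant. The demand is methyl transfer to a ketone beside three acetates and a lactone.

36 to 34: the C8–O bond is cut to an enol derivative of the α-keto lactone. Oxygen is delivered to an enolate carbon, so the C5=C6 alkene is never exposed to an electrophilic oxidant. The demand is attack on the lactone face opposite the C7 side chain.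

34 to 19 + 30: the C8–C9 bond is cut between an aldehyde carbon (ring A) and an iodoalkene carbon (lactone), with C9 then reset by oxidation and hydride reduction (31, 32, 33). This splits the molecule into two fragments of similar size. The demand is a coupling that tolerates esters and silyl ethers, and a ketone reduction ruled by C10.

30 to 28: the C8–iodine and O–silicon bonds are cut (via 29), leaving a 5-substituted 3-hydroxybutenolide whose enol carbon C8 is nucleophilic.

28 to 25: the lactone C–O bond and the C17–O bond are cut (27, 26). The oxygen at C17 comes from a C–Si bond placed regioselectively on an alkyne. The demand is silicon at the alkyne carbon remote from the hydroxyl.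

25 to 23 + 24: the C7–C8 bond is cut to an enal and an alkynyl ester. This is the step that sets C7, under catalyst control.

23 to 20: the enal is traced through 22 and 21 to a six-membered unsaturated lactone, whose ring locks the Z geometry of C5=C6 from the start.

19 to 16: the C9 aldehyde goes back to a benzyl ether (18, 17), and the C11–H and C20–H bonds are cut to an exocyclic alkene. Hydrogen adds from the α face, away from the C15 methyl, which sets the 11β-methyl group.

16 to 14: the acetates are removed (15) and the C12–H bond is cut to a ketone. The 14α-hydroxyl delivers hydride internally, giving the anti 1,3-diol.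

14 to 11: the C11=C20 bond is cut to a β-hydroxy ketone. The forward step must enolise towards C11 and not towards C13.

11 to 7: protecting-group and oxidation-level changes only (10, 9, 8).

7 to 6 + 3: the C1–C14 and C10–C11 bonds are cut in a Diels–Alder sense. One step sets C1, C10 and C14 and the quaternary centre. The demand is endo selectivity and enantioface control.

6 to 4 + 5 and 3 to 2 to 1: a Wittig disconnection of the dienophile, and enol silylation and alkoxy exchange for the diene.

## Other disconnections considered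

Alternative 1: Cut C5=C6; forward key step is ring-closing metathesis of the seco-diene A1 (isopropenyl at C4, vinyl at C7, all esters in place) with the second-generation Grubbs catalyst. This is the first idea that comes to mind. It would have to form a trisubstituted alkene in a strained ten-membered ring from a 1,1-disubstituted alkene and a vinyl group on an oxygen-bearing carbon, which favours oligomers and gives no control of the Z geometry. It creates no stereocentre, so A1 must already hold all eleven, with C2 and C3 set in an open chain beside the quaternary C1. The chosen plan makes C2 and C3 in the ring closure itself and takes the Z-alkene from a ring.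

Alternative 2: Cut C8–C9; forward key step is a pinacol coupling of the keto aldehyde A2 (C9 aldehyde on ring A, C8 ketone in the 3-hydroxy-3-methylfuran-2,4-dione) to the 9-hydroxy macrocycle A3. The tether through C7 would give the correct cis ring fusion at C8, which is attractive. But the C8 ketyl is flanked by the C17–O bond, which stands perpendicular to the lactone plane and is set up for β-elimination. H7 is α to the ketone and epimerisable. C2 and C3 would still have to be made stereoselectively in an open chain. The chosen C2–C3 coupling has no leaving group next to either ketyl.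

Alternative 3: Cut C3–C4; forward key step is intramolecular alkylation of the protected C3 cyanohydrin anion by the (Z)-allylic chloride in A4, then unmasking to the C3 ketone A5. This is a reliable umpolung ring closure for ten-membered rings. But the strong amide base is incompatible with four acetates, so A4 must be fully silylated and re-acylated at the end. C2 must be set earlier and C3 afterwards by a separate reduction, and no stereocentre is formed in the ring closure. It costs about six more steps than the chosen plan.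

Key step: step 30

Remarks on the chemistry:
- Briarane numbering (C1–C20) is used for all intermediates; α and β refer to the carbocycles drawn with the C15 methyl β.
- The absolute sense of the two catalyst-controlled steps (4 and 17) is assumed as drawn; the antipodal catalyst or ligand is used if the opposite sense is found.
- 4-Methyl-5,6-dihydro-2H-pyran-2-one (the dehydration product of mevalonolactone) is taken as commercially available.

## Steps

Step 1
Reactants: 1 (E)-4-methoxybut-3-en-2-one
Product: 2 (E)-4-[(4-methoxybenzyl)oxy]but-3-en-2-one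
Conditions: 4-methoxybenzyl alcohol (1.2 equiv), pyridinium p-toluenesulfonate (5 mol %), toluene, 70 °C, reduced pressure
Reagents that add atoms: 4-methoxybenzyl alcohol, COc1ccc(CO)cc1
Why: Acid-catalysed alkoxy exchange (addition–elimination) on the vinylogous ester, driven by removal of methanol; the E isomer is the thermodynamic product.

Step 2
Reactants: 2 (E)-4-[(4-methoxybenzyl)oxy]but-3-en-2-one
Product: 3 (E)-1-[(4-methoxybenzyl)oxy]-3-(trimethylsilyloxy)buta-1,3-diene
Conditions: Me3SiOTf, Et3N, Et2O, 0 °C
Reagents that add atoms: trimethylsilyl triflate, C[Si](C)(C)OS(=O)(=O)C(F)(F)F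
Why: Soft enolisation of the methyl ketone gives the 1-alkoxy-3-silyloxy diene; only the methyl group can enolise.

Step 3
Reactants: 4 (benzyloxy)acetaldehyde; 5 2-(triphenylphosphoranylidene)propanal
Product: 6 (E)-4-(benzyloxy)-2-methylbut-2-enal
Conditions: toluene, 80 °C
Reagents that add atoms: none
Why: Wittig olefination with a stabilised ylide, which gives the E-configured α-methyl enal.

Step 4
Reactants: 6 (E)-4-(benzyloxy)-2-methylbut-2-enal; 3 (E)-1-[(4-methoxybenzyl)oxy]-3-(trimethylsilyloxy)buta-1,3-diene
Product: 7 cycloadduct: cyclohex-12-ene with 1β-methyl, 1α-formyl, 10β-(benzyloxymethyl), 14α-(4-methoxybenzyloxy) and 12-(trimethylsilyloxy) groups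
Conditions: protonated (R)-o-tolyl-diphenylprolinol oxazaborolidine (oxazaborolidinium triflimide, 20 mol %), CH2Cl2, −78 °C
Reagents that add atoms: none
Why: Lewis-acid-catalysed enantioselective Diels–Alder reaction with the normal regiochemistry of 1-alkoxy-3-silyloxy dienes (C11 to C10, C14 to C1). The E dienophile places C9 trans to the formyl group, the endo rule places the formyl group cis to the C14 oxygen, and the chiral boron cation selects the enantioface, so C1, C10 and C14 are set together.

Step 5
Reactants: 7 cycloadduct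
Product: 9 1α-(hydroxymethyl)-1β-methyl-10β-(benzyloxymethyl)-14α-(4-methoxybenzyloxy)cyclohexan-12-one, via silyl enol ether alcohol 8 (not isolated)
Conditions: iBu2AlH, CH2Cl2, −78 °C; then 0.5 M HCl, THF, 0 °C
Reagents that add atoms: none
Why: Hydride reduction of the only carbonyl group, then mild acid hydrolysis of the trimethylsilyl enol ether; cold dilute acid should not eliminate the β-alkoxy group.

Step 6
Reactants: 9 keto alcohol
Product: 10 1α-(tert-butyldimethylsilyloxymethyl)-1β-methyl-10β-(benzyloxymethyl)-14α-(4-methoxybenzyloxy)cyclohexan-12-one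
Conditions: tBuMe2SiCl, imidazole, DMF, rt
Reagents that add atoms: tert-butyldimethylsilyl chloride, CC(C)(C)[Si](C)(C)Cl
Why: Standard silylation of the primary (neopentyl) alcohol; this group masks C2 until step 28.

Step 7
Reactants: 10 silyl ether
Product: 11 14α-hydroxy-1α-(tert-butyldimethylsilyloxymethyl)-1β-methyl-10β-(benzyloxymethyl)cyclohexan-12-one
Conditions: DDQ, CH2Cl2/pH 7 buffer, 0 °C
Reagents that add atoms: none
Why: Oxidative cleavage of the 4-methoxybenzyl ether; the benzyl and silyl ethers are stable to DDQ.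

Step 8
Reactants: 11 β-hydroxy ketone
Product: 14 11-methylidene-14α-hydroxy-12-ketone, via Mannich base 12 (not isolated), via ammonium iodide 13 (not isolated)
Conditions: LiN(iPr)2 (2.2 equiv), THF, −78 °C; CH2=NMe2+ I−, −78 to 0 °C; then MeI, CH2Cl2, rt; then aq NaHCO3, rt
Reagents that add atoms: dimethyl(methylidene)ammonium iodide, C=[N+](C)C.[I-]
Why: The lithium alkoxide at C14 steers the second deprotonation to C11 (α′, away from the alkoxide-bearing side), as in dianions of β-hydroxy ketones. Mannich reaction, quaternisation and mild E1cB elimination then give the α-methylene ketone; bicarbonate avoids migration of the alkene into the ring.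

Step 9
Reactants: 14 11-methylidene-14α-hydroxy-12-ketone
Product: 15 11-methylidene-12β,14α-diol
Conditions: Me4NBH(OAc)3, MeCN/AcOH (1:1), −30 °C
Reagents that add atoms: none
Why: Evans–Saksena reduction: the acetoxyborohydride bound to the 14α-hydroxyl delivers hydride internally to the α face of the C12 ketone, giving the 12β-alcohol (1,3-anti diol).

Step 10
Reactants: 15 diol
Product: 16 11-methylidene-12β,14α-diacetate
Conditions: Ac2O, DMAP, pyridine, rt
Reagents that add atoms: acetic anhydride, CC(=O)OC(C)=O
Why: Acetylation of both secondary alcohols installs two of the final ester groups early.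

Step 11
Reactants: 16 diacetate
Product: 17 11β-methyl-12β,14α-diacetate with 10β-(benzyloxymethyl) and 1α-(tert-butyldimethylsilyloxymethyl) groups
Conditions: H2 (4 atm), RhCl(PPh3)3 (10 mol %), benzene/EtOH (1:1), rt
Reagents that add atoms: none
Why: Homogeneous hydrogenation of the 1,1-disubstituted alkene from the α face, opposite to the C15 methyl and to the β substituents at C10 and C12, sets the 11β-methyl group. This catalyst does not hydrogenolyse allylic acetates or benzyl ethers.

Step 12
Reactants: 17 benzyl ether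
Product: 18 10β-(hydroxymethyl)-1β,11β-dimethyl-1α-(tert-butyldimethylsilyloxymethyl)cyclohexane-12β,14α-diyl diacetate
Conditions: H2 (1 atm), Pd(OH)2/C, EtOAc, rt
Reagents that add atoms: none
Why: Hydrogenolysis of the benzyl ether under neutral conditions, which leaves the acetates and the silyl ether in place.

Step 13
Reactants: 18 primary alcohol
Product: 19 ring A aldehyde: 10β-formyl-1β,11β-dimethyl-1α-(tert-butyldimethylsilyloxymethyl)cyclohexane-12β,14α-diyl diacetate
Conditions: Dess–Martin periodinane, NaHCO3, CH2Cl2, 0 °C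
Reagents that add atoms: none
Why: Buffered periodinane oxidation gives the C9 aldehyde without epimerising C10.

Step 14
Reactants: 20 4-methyl-5,6-dihydro-2H-pyran-2-one
Product: 21 (Z)-5-hydroxy-N-methoxy-N,3-dimethylpent-2-enamide
Conditions: MeNH(OMe)·HCl, Me3Al, CH2Cl2, 0 °C to rt; 1 M HCl, 0 °C
Reagents that add atoms: N,O-dimethylhydroxylamine hydrochloride, CNOC.Cl
Why: Aminolysis of the lactone by the dimethylaluminium amide (Weinreb amide formation); the Z geometry of the future C5=C6 bond comes from the ring and is kept.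

Step 15
Reactants: 21 hydroxy amide
Product: 22 (Z)-5-(tert-butyldiphenylsilyloxy)-N-methoxy-N,3-dimethylpent-2-enamide
Conditions: tBuPh2SiCl, imidazole, DMF, rt
Reagents that add atoms: tert-butyldiphenylsilyl chloride, CC(C)(C)[Si](Cl)(c1ccccc1)c1ccccc1
Why: Silylation of the primary alcohol (the future C3 oxygen) with a group that survives fluoride at low temperature in step 26.

Step 16
Reactants: 22 silyl ether amide
Product: 23 (Z)-5-(tert-butyldiphenylsilyloxy)-3-methylpent-2-enal
Conditions: iBu2AlH, THF, −78 °C; aq potassium sodium tartrate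
Reagents that add atoms: none
Why: Reduction of the Weinreb amide stops at the aldehyde through the chelated tetrahedral intermediate; low temperature and neutral work-up keep the Z geometry.

Step 17
Reactants: 23 (Z)-enal; 24 methyl propiolate
Product: 25 methyl (S,Z)-8-(tert-butyldiphenylsilyloxy)-4-hydroxy-6-methyloct-5-en-2-ynoate
Conditions: Me2Zn (3 equiv), (R,R)-ProPhenol (20 mol %), Ph3PO (40 mol %), toluene, 4 °C
Reagents that add atoms: none
Why: Zinc alkynylide addition to the aldehyde under control of the dinuclear zinc–ProPhenol catalyst (catalytic asymmetric alkynylation, for which enals are good substrates); this sets C7.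

Step 18
Reactants: 25 hydroxy ynoate
Product: 26 methyl (2Z,4S,5Z)-8-(tert-butyldiphenylsilyloxy)-4-hydroxy-6-methyl-2-(triethoxysilyl)octa-2,5-dienoate
Conditions: (EtO)3SiH (1.3 equiv), [Cp*Ru(MeCN)3]PF6 (3 mol %), CH2Cl2, 0 °C to rt
Reagents that add atoms: triethoxysilane, CCO[SiH](OCC)OCC
Why: Ruthenium-catalysed trans-hydrosilylation of the alkyne; silicon goes to the carbon remote from the hydroxyl, which is also α to the ester (C17), and the trisubstituted alkene is untouched.

Step 19
Reactants: 26 alkenylsilane
Product: 28 (S)-5-[(Z)-4-(tert-butyldiphenylsilyloxy)-2-methylbut-1-enyl]-3-hydroxyfuran-2(5H)-one, via keto ester 27 (not isolated)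
Conditions: KF, KHCO3, 30% H2O2, THF/MeOH (1:1), 0 °C to rt; AcOH to pH 4
Reagents that add atoms: hydrogen peroxide, OO
Why: Tamao–Fleming oxidation of the alkenyl(trialkoxy)silane gives the enol of the α-keto ester, which lactonises onto the C7 hydroxyl to the 3-hydroxybutenolide; bicarbonate is too weak to epimerise C7.

Step 20
Reactants: 28 3-hydroxybutenolide
Product: 29 (S)-5-[(Z)-4-(tert-butyldiphenylsilyloxy)-2-methylbut-1-enyl]-3-hydroxy-4-iodofuran-2(5H)-one
Conditions: N-iodosuccinimide (1.05 equiv), MeCN, 0 °C, dark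
Reagents that add atoms: N-iodosuccinimide, O=C1CCC(=O)N1I
Why: Electrophilic iodination of the enol at its nucleophilic carbon C8; the enol is far more nucleophilic than the trisubstituted alkene.

Step 21
Reactants: 29 iodo enol
Product: 30 (S)-3-(tert-butyldimethylsilyloxy)-5-[(Z)-4-(tert-butyldiphenylsilyloxy)-2-methylbut-1-enyl]-4-iodofuran-2(5H)-one
Conditions: tBuMe2SiOTf, 2,6-lutidine, CH2Cl2, −78 °C
Reagents that add atoms: tert-butyldimethylsilyl triflate, CC(C)(C)[Si](C)(C)OS(=O)(=O)C(F)(F)F
Why: O-silylation of the acidic enol with a hindered base, which does not remove H7.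

Step 22
Reactants: 19 ring A aldehyde; 30 iodo butenolide
Product: 31 C8–C9 coupled allylic alcohol (mixture of C9 epimers)
Conditions: CrCl2 (4 equiv), NiCl2 (2 mol %), DMSO/THF (3:1), rt
Reagents that add atoms: none
Why: Nozaki–Hiyama–Kishi coupling: zerovalent nickel inserts into the β-iodo enoate, the alkenyl group passes to trivalent chromium and adds to the aldehyde; acetates, the lactone and silyl ethers are tolerated. A Felkin–Anh addition of carbon should favour the 9R alcohol, so the mixture is carried on and C9 is reset in steps 23 and 24.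

Step 23
Reactants: 31 allylic alcohols
Product: 32 C9 ketone
Conditions: Dess–Martin periodinane, NaHCO3, CH2Cl2, 0 °C
Reagents that add atoms: none
Why: Oxidation of both epimeric allylic alcohols to one ketone; buffered conditions leave C10, C7 and the enol silyl ether unchanged.

Step 24
Reactants: 32 C9 ketone
Product: 33 (9S)-allylic alcohol
Conditions: NaBH4, CeCl3·7H2O, MeOH/THF, −78 °C
Reagents that add atoms: none
Why: Luche 1,2-reduction; by the Felkin–Anh model hydride attacks anti to the quaternary C1 on C10, which gives the 9S alcohol from either epimer of 31.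

Step 25
Reactants: 33 (9S)-alcohol
Product: 34 (9S)-acetate
Conditions: Ac2O, DMAP, pyridine, CH2Cl2, 0 °C to rt
Reagents that add atoms: acetic anhydride, CC(=O)OC(C)=O
Why: Acetylation installs the C9 ester and protects O9 before the oxidations that follow.

Step 26
Reactants: 34 enol silyl ether
Product: 36 8-hydroxy-17-oxo lactone (8R), via ammonium enolate 35 (not isolated)
Conditions: Bu4NF (1.0 equiv), THF, −78 °C; then 2-(phenylsulfonyl)-3-phenyloxaziridine (1.5 equiv), −78 to −40 °C; AcOH quench
Reagents that add atoms: 2-(phenylsulfonyl)-3-phenyloxaziridine, O=S(=O)(N1OC1c1ccccc1)c1ccccc1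
Why: Fluoride cleaves the labile enol silyl ether and the enolate is hydroxylated at C8 by the N-sulfonyloxaziridine, a reagent inert to the C5=C6 alkene and to acetates. Attack occurs anti to the C7 side chain and anti to ring A, which allylic 1,3-strain (H9 eclipsing C8=C17) holds on the same face, so the 8-hydroxyl ends cis to H7.

Step 27
Reactants: 36 α-keto lactone
Product: 37 8,17-dihydroxy lactone (8R,17R) with 2-O-tert-butyldimethylsilyl and 3-O-tert-butyldiphenylsilyl groups
Conditions: MeTi(OiPr)3 (4 equiv), THF, −40 to 0 °C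
Reagents that add atoms: methyltitanium triisopropoxide, C[Ti](OC(C)C)(OC(C)C)OC(C)C
Why: The methyltitanium reagent adds to the activated C17 ketone and not to acetates or the lactone. Methyl is delivered from the titanium alkoxide of the 8-hydroxyl, on the face anti to C9, so the 17-hydroxyl ends trans to the 8-hydroxyl and cis to C9.

Step 28
Reactants: 37 bis-silyl ether
Product: 38 seco 2,3-diol (primary alcohols at C2 and C3)
Conditions: HF·pyridine, pyridine/THF, 0 °C to rt
Reagents that add atoms: none
Why: Buffered fluoride removes both primary silyl ethers; acetates, the lactone and the tertiary alcohols are stable, and the buffered medium limits acetyl migration from O14 to O2.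

Step 29
Reactants: 38 seco diol
Product: 39 seco C2,C3-dialdehyde
Conditions: Dess–Martin periodinane (3 equiv), NaHCO3, CH2Cl2, 0 °C; used at once
Reagents that add atoms: none
Why: Double periodinane oxidation; tertiary alcohols do not react, and buffering with immediate use limits migration of the C5=C6 bond into conjugation with the C3 aldehyde.

Step 30
Reactants: 39 seco C2,C3-dialdehyde
Product: 40 macrocyclic (2R,3S)-diol (2,3-dideacyl target)
Conditions: SmI2 (3 equiv), THF, slow addition of 39 to 2 mM, −78 °C to rt
Reagents that add atoms: none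
Why: Samarium diiodide transfers an electron to the less hindered C3 aldehyde, the ketyl adds in a 10-exo-trig radical step to the C2 aldehyde held on trivalent samarium, and a second electron transfer gives the samarium diolate (closest known reaction type: intramolecular pinacol coupling of dialdehydes by samarium diiodide or low-valent titanium, known for medium rings). The ten-membered ring B is the only ring closed. C2 is controlled by 1,3-chelation of the Cram chelate type: trivalent samarium bridges the C2 oxygen and the carbonyl oxygen of the cis 14α-acetate, which fixes the formyl rotamer so that C3 bonds on the face syn to the small C15 methyl and anti to C10, giving 2R. C3 is controlled by the same metal: both oxygens sit on one samarium (O–C–C–O synclinal) while the Z-alkene and the cis-fused lactone impose a gauche C1–C2–C3–C4 ring torsion, which corresponds to the erythro (cis) diol, giving 3S. The step needs reduction of two aldehydes beside a lactone, three acetates and an α-hydroxy ester; this is secured by the gap in reduction potential at −78 °C without HMPA and by the absence of any leaving group α to either ketyl (C1 quaternary, C4 methylene). It also needs ring closure to beat oligomerisation, which slow addition at high dilution and the pre-organisation by ring A, the Z-alkene and the lactone should provide.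

Step 31
Reactants: 40 macrocyclic diol
Product: 41 3-O-butanoyl-2-hydroxy macrocycle
Conditions: (PrCO)2O (1.1 equiv), 2,4,6-collidine, DMAP (5 mol %), CH2Cl2, −40 °C
Reagents that add atoms: butanoic anhydride, CCCC(=O)OC(=O)CCC
Why: Acylation at the less hindered C3 hydroxyl (next to the C4 methylene); the C2 hydroxyl is neopentyl and the C8 and C17 hydroxyls are tertiary.

Step 32
Reactants: 41 3-butanoate
Product: 42 target CNP0251217.1
Conditions: Ac2O, pyridine, DMAP (cat.), CH2Cl2, 0 °C to rt
Reagents that add atoms: acetic anhydride, CC(=O)OC(C)=O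
Why: Acetylation of the remaining secondary hydroxyl at C2; the tertiary hydroxyls should not acylate under these conditions, and the butanoate has no drive to migrate to the more hindered O2.

## Compound list

1 | (E)-4-methoxybut-3-en-2-one | CO/C=C/C(C)=O | starting material
2 | (E)-4-[(4-methoxybenzyl)oxy]but-3-en-2-one | COc1ccc(CO/C=C/C(C)=O)cc1 | intermediate
3 | (E)-1-[(4-methoxybenzyl)oxy]-3-(trimethylsilyloxy)buta-1,3-diene | COc1ccc(CO/C=C/C(=C)O[Si](C)(C)C)cc1 | intermediate
4 | (benzyloxy)acetaldehyde | O=CCOCc1ccccc1 | starting material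
5 | 2-(triphenylphosphoranylidene)propanal | CC(C=O)=P(c1ccccc1)(c1ccccc1)c1ccccc1 | starting material
6 | (E)-4-(benzyloxy)-2-methylbut-2-enal | O=C/C(C)=C/COCc1ccccc1 | intermediate
7 | cycloadduct: 1β-methyl-1α-formyl-10β-(benzyloxymethyl)-14α-(4-methoxybenzyloxy)-12-(trimethylsilyloxy)cyclohex-12-ene | c1ccccc1COC[C@H]2CC(O[Si](C)(C)C)=C[C@H](OCc3ccc(OC)cc3)[C@]2(C)C=O | intermediate
8 | 1α-hydroxymethyl analogue of 7 (silyl enol ether intact) | c1ccccc1COC[C@H]2CC(O[Si](C)(C)C)=C[C@H](OCc3ccc(OC)cc3)[C@]2(C)CO | intermediate (not isolated)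
9 | 1α-(hydroxymethyl)-1β-methyl-10β-(benzyloxymethyl)-14α-(4-methoxybenzyloxy)cyclohexan-12-one | c1ccccc1COC[C@H]2CC(=O)C[C@H](OCc3ccc(OC)cc3)[C@]2(C)CO | intermediate
10 | 1α-(tert-butyldimethylsilyloxymethyl) ether of 9 | c1ccccc1COC[C@H]2CC(=O)C[C@H](OCc3ccc(OC)cc3)[C@]2(C)CO[Si](C)(C)C(C)(C)C | intermediate
11 | 14α-hydroxy-1α-(tert-butyldimethylsilyloxymethyl)-1β-methyl-10β-(benzyloxymethyl)cyclohexan-12-one | c1ccccc1COC[C@H]2CC(=O)C[C@H](O)[C@]2(C)CO[Si](C)(C)C(C)(C)C | intermediate
12 | 11-(dimethylaminomethyl) derivative of 11 (C11 epimers) | c1ccccc1COC[C@H]2C(CN(C)C)C(=O)C[C@H](O)[C@]2(C)CO[Si](C)(C)C(C)(C)C | intermediate (not isolated)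
13 | 11-(trimethylammoniomethyl) iodide of 11 (C11 epimers) | c1ccccc1COC[C@H]2C(C[N+](C)(C)C)C(=O)C[C@H](O)[C@]2(C)CO[Si](C)(C)C(C)(C)C.[I-] | intermediate (not isolated)
14 | 11-methylidene-14α-hydroxy-12-ketone | c1ccccc1COC[C@H]2C(=C)C(=O)C[C@H](O)[C@]2(C)CO[Si](C)(C)C(C)(C)C | intermediate
15 | 11-methylidene-12β,14α-diol | c1ccccc1COC[C@H]2C(=C)[C@@H](O)C[C@H](O)[C@]2(C)CO[Si](C)(C)C(C)(C)C | intermediate
16 | 11-methylidene-12β,14α-diacetate | c1ccccc1COC[C@H]2C(=C)[C@@H](OC(C)=O)C[C@H](OC(C)=O)[C@]2(C)CO[Si](C)(C)C(C)(C)C | intermediate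
17 | 11β-methyl-12β,14α-diacetate, 10β-(benzyloxymethyl) | c1ccccc1COC[C@H]2[C@@H](C)[C@@H](OC(C)=O)C[C@H](OC(C)=O)[C@]2(C)CO[Si](C)(C)C(C)(C)C | intermediate
18 | 10β-(hydroxymethyl)-1β,11β-dimethyl-1α-(tert-butyldimethylsilyloxymethyl)cyclohexane-12β,14α-diyl diacetate | OC[C@H]1[C@@H](C)[C@@H](OC(C)=O)C[C@H](OC(C)=O)[C@]1(C)CO[Si](C)(C)C(C)(C)C | intermediate
19 | ring A aldehyde: 10β-formyl-1β,11β-dimethyl-1α-(tert-butyldimethylsilyloxymethyl)cyclohexane-12β,14α-diyl diacetate | O=C[C@H]1[C@@H](C)[C@@H](OC(C)=O)C[C@H](OC(C)=O)[C@]1(C)CO[Si](C)(C)C(C)(C)C | intermediate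
20 | 4-methyl-5,6-dihydro-2H-pyran-2-one | CC1=CC(=O)OCC1 | starting material
21 | (Z)-5-hydroxy-N-methoxy-N,3-dimethylpent-2-enamide | OCC/C(C)=C\C(=O)N(C)OC | intermediate
22 | (Z)-5-(tert-butyldiphenylsilyloxy)-N-methoxy-N,3-dimethylpent-2-enamide | CC(C)(C)[Si](c1ccccc1)(c1ccccc1)OCC/C(C)=C\C(=O)N(C)OC | intermediate
23 | (Z)-5-(tert-butyldiphenylsilyloxy)-3-methylpent-2-enal | CC(C)(C)[Si](c1ccccc1)(c1ccccc1)OCC/C(C)=C\C=O | intermediate
24 | methyl propiolate | C#CC(=O)OC | starting material
25 | methyl (S,Z)-8-(tert-butyldiphenylsilyloxy)-4-hydroxy-6-methyloct-5-en-2-ynoate | CC(C)(C)[Si](c1ccccc1)(c1ccccc1)OCC/C(C)=C\[C@@H](C#CC(=O)OC)O | intermediate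
26 | methyl (2Z,4S,5Z)-8-(tert-butyldiphenylsilyloxy)-4-hydroxy-6-methyl-2-(triethoxysilyl)octa-2,5-dienoate | CC(C)(C)[Si](c1ccccc1)(c1ccccc1)OCC/C(C)=C\[C@@H](/C=C(/C(=O)OC)[Si](OCC)(OCC)OCC)O | intermediate
27 | methyl (Z)-8-(tert-butyldiphenylsilyloxy)-4-hydroxy-6-methyl-2-oxooct-5-enoate (C7 configuration as in 25) | CC(C)(C)[Si](c1ccccc1)(c1ccccc1)OCC/C(C)=C\[C@@H](CC(=O)C(=O)OC)O | intermediate (not isolated)
28 | (S)-5-[(Z)-4-(tert-butyldiphenylsilyloxy)-2-methylbut-1-enyl]-3-hydroxyfuran-2(5H)-one | CC(C)(C)[Si](c1ccccc1)(c1ccccc1)OCC/C(C)=C\[C@@H]2OC(=O)C(O)=C2 | intermediate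
29 | (S)-5-[(Z)-4-(tert-butyldiphenylsilyloxy)-2-methylbut-1-enyl]-3-hydroxy-4-iodofuran-2(5H)-one | CC(C)(C)[Si](c1ccccc1)(c1ccccc1)OCC/C(C)=C\[C@@H]2OC(=O)C(O)=C2I | intermediate
30 | (S)-3-(tert-butyldimethylsilyloxy)-5-[(Z)-4-(tert-butyldiphenylsilyloxy)-2-methylbut-1-enyl]-4-iodofuran-2(5H)-one | CC(C)(C)[Si](c1ccccc1)(c1ccccc1)OCC/C(C)=C\[C@@H]2OC(=O)C(O[Si](C)(C)C(C)(C)C)=C2I | intermediate
31 | coupled allylic alcohol: butenolide 30 joined at C8 to C9(OH) of ring A unit 19 (7S; C9 epimers) | CC(C)(C)[Si](c1ccccc1)(c1ccccc1)OCC/C(C)=C\[C@@H]2OC(=O)C(O[Si](C)(C)C(C)(C)C)=C2C(O)[C@H]3[C@@H](C)[C@@H](OC(C)=O)C[C@H](OC(C)=O)[C@]3(C)CO[Si](C)(C)C(C)(C)C | intermediate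
32 | C9 ketone of 31 | CC(C)(C)[Si](c1ccccc1)(c1ccccc1)OCC/C(C)=C\[C@@H]2OC(=O)C(O[Si](C)(C)C(C)(C)C)=C2C(=O)[C@H]3[C@@H](C)[C@@H](OC(C)=O)C[C@H](OC(C)=O)[C@]3(C)CO[Si](C)(C)C(C)(C)C | intermediate
33 | (7S,9S)-allylic alcohol | CC(C)(C)[Si](c1ccccc1)(c1ccccc1)OCC/C(C)=C\[C@@H]2OC(=O)C(O[Si](C)(C)C(C)(C)C)=C2[C@@H](O)[C@H]3[C@@H](C)[C@@H](OC(C)=O)C[C@H](OC(C)=O)[C@]3(C)CO[Si](C)(C)C(C)(C)C | intermediate
34 | (7S,9S)-9-acetate | CC(C)(C)[Si](c1ccccc1)(c1ccccc1)OCC/C(C)=C\[C@@H]2OC(=O)C(O[Si](C)(C)C(C)(C)C)=C2[C@@H](OC(C)=O)[C@H]3[C@@H](C)[C@@H](OC(C)=O)C[C@H](OC(C)=O)[C@]3(C)CO[Si](C)(C)C(C)(C)C | intermediate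
35 | tetrabutylammonium enolate of the α-keto lactone (O17 enolate) | CC(C)(C)[Si](c1ccccc1)(c1ccccc1)OCC/C(C)=C\[C@@H]2OC(=O)C([O-])=C2[C@@H](OC(C)=O)[C@H]3[C@@H](C)[C@@H](OC(C)=O)C[C@H](OC(C)=O)[C@]3(C)CO[Si](C)(C)C(C)(C)C.CCCC[N+](CCCC)(CCCC)CCCC | intermediate (not isolated)
36 | (7S,8R,9S)-8-hydroxy-17-oxo lactone | CC(C)(C)[Si](c1ccccc1)(c1ccccc1)OCC/C(C)=C\[C@@H]2OC(=O)C(=O)[C@]2(O)[C@@H](OC(C)=O)[C@H]3[C@@H](C)[C@@H](OC(C)=O)C[C@H](OC(C)=O)[C@]3(C)CO[Si](C)(C)C(C)(C)C | intermediate
37 | (7S,8R,9S,17R)-8,17-dihydroxy lactone, 2-O-tert-butyldimethylsilyl, 3-O-tert-butyldiphenylsilyl | CC(C)(C)[Si](c1ccccc1)(c1ccccc1)OCC/C(C)=C\[C@@H]2OC(=O)[C@](C)(O)[C@]2(O)[C@@H](OC(C)=O)[C@H]3[C@@H](C)[C@@H](OC(C)=O)C[C@H](OC(C)=O)[C@]3(C)CO[Si](C)(C)C(C)(C)C | intermediate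
38 | seco 2,3-diol (primary alcohols at C2 and C3) | OCC/C(C)=C\[C@@H]1OC(=O)[C@](C)(O)[C@]1(O)[C@@H](OC(C)=O)[C@H]2[C@@H](C)[C@@H](OC(C)=O)C[C@H](OC(C)=O)[C@]2(C)CO | intermediate
39 | seco C2,C3-dialdehyde | O=CC/C(C)=C\[C@@H]1OC(=O)[C@](C)(O)[C@]1(O)[C@@H](OC(C)=O)[C@H]2[C@@H](C)[C@@H](OC(C)=O)C[C@H](OC(C)=O)[C@]2(C)C=O | intermediate
40 | macrocyclic (2R,3S)-diol: 9,12,14-triacetoxy-2,3,8,17-tetrahydroxybriar-5Z-en-19,7-olide | O[C@H]1C/C(C)=C\[C@@H]2OC(=O)[C@](C)(O)[C@]2(O)[C@@H](OC(C)=O)[C@H]2[C@@H](C)[C@@H](OC(C)=O)C[C@H](OC(C)=O)[C@]2(C)[C@H]1O | intermediate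
41 | 3-O-butanoyl derivative of 40 | CCCC(=O)O[C@H]1C/C(C)=C\[C@@H]2OC(=O)[C@](C)(O)[C@]2(O)[C@@H](OC(C)=O)[C@H]2[C@@H](C)[C@@H](OC(C)=O)C[C@H](OC(C)=O)[C@]2(C)[C@H]1O | intermediate
42 | CNP0251217.1: (1R,2R,3S,5Z,7S,8R,9S,10S,11R,12S,14S,17R)-2,9,12,14-tetraacetoxy-3-butanoyloxy-8,17-dihydroxybriar-5-en-19,7-olide | CCCC(=O)O[C@H]1C/C(C)=C\[C@@H]2OC(=O)[C@](C)(O)[C@]2(O)[C@@H](OC(C)=O)[C@H]2[C@@H](C)[C@@H](OC(C)=O)C[C@H](OC(C)=O)[C@]2(C)[C@H]1OC(C)=O | target

## Step count and least certain steps

Total: 32 steps. Longest linear sequence: 23 steps (1, 2, 3, 7, then 9–11 and 14–19, then 31–34 and 36–42; steps 1, 2, 4–13, 22–32).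

Step 30 (key step). The most likely failure is the wrong relative configuration: the C–C bond may form through an anticlinal ring torsion and give the threo (2,3-trans) diol, because ten-membered pinacol closures do not have the built-in cis preference of small rings. Simple reduction of the aldehydes and oligomerisation may also compete. Fallback: the stereocontrol at C3 is moved from the coupling to a hydride reduction. Setting out from 39, the coupling is run as before; the C3-epimeric diol, 3-epi-40 F1, is oxidised at its less hindered C3 carbinol (Dess–Martin periodinane, 1.1 equiv, 0 °C) to the 2-hydroxy-3-ketone F2. Chelation-controlled reduction with Zn(BH4)2 (zinc bridging the C2 hydroxyl and the C3 carbonyl) should return the erythro diol 40, where the route is rejoined.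

Step 26. After hydroxylation the C8 alkoxide sits next to the very electrophilic C17 ketone, so base-induced α-ketol rearrangement (shift of C9 or C7 to C17) may occur; facial selectivity may also erode. Fallback: the free alkoxide is avoided. Setting out from 34, the neutral enol silyl ether is oxidised directly by the same oxaziridine in a Rubottom-type reaction with silyl transfer to the 8-silyloxy-17-ketone F3. MeTi(OiPr)3 then gives the 8-silyloxy-17-hydroxy lactone F4, and the fluoride treatment of step 28 removes all three silyl groups and rejoins the route at 38.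

Step 19. The nascent α-keto ester may be cleaved by excess peroxide in a Baeyer–Villiger-type process before it lactonises, and oxidation of the electron-poor C–Si bond may be slow. Fallback: peroxide is avoided altogether. Setting out from 23, the lithiated RAMP or SAMP hydrazone of methyl pyruvate F5 (made from methyl pyruvate and the enantiomer of 1-amino-2-(methoxymethyl)pyrrolidine that gives the drawn C7 configuration) is added to the aldehyde to give the γ-hydroxy hydrazone F6, with C7 set by the auxiliary. Hydrolytic cleavage of the hydrazone with aqueous oxalic acid and lactonisation give 28, where the route is rejoined.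

Step 22. Both partners are hindered (a tetrasubstituted iodoalkene and an aldehyde between a quaternary and a tertiary carbon), so oxidative addition and carbonyl addition may be slow and protodeiodination may take over. Fallback: the polarity of the lactone partner is reversed. Setting out from 28, the enol is silylated to the 3-silyloxybutenolide F7, which reacts as a silyl enol ether with 19 in a BF3·OEt2-mediated Mukaiyama aldol addition to give the 4-(hydroxyalkyl)-3-hydroxybutenolide F8. Silylation of the acidic enol only (tBuMe2SiOTf, 1 equiv, 2,6-lutidine, −78 °C) gives 31, where the route is rejoined.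

Step 4. The acid-labile silyloxy diene may decompose or react by a stepwise Mukaiyama–Michael path, and the trisubstituted enal may give poor enantioface selection. Fallback: asymmetric catalysis is replaced by resolution. Setting out from 6 and 3, the cycloaddition is run without chiral catalyst (toluene, 80 °C, or Et2AlCl at −78 °C) to give 7 together with its enantiomer ent-7 F9. The operations of step 5 give 9 and ent-9 F10. A lipase (with vinyl acetate), screened so that the unwanted enantiomer is acylated to the acetate F11, leaves 9, where the route is rejoined.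

## Further compounds

F1 | step 30 | 3-epi-40, the (2R,3R) threo diol | O[C@@H]1C/C(C)=C\[C@@H]2OC(=O)[C@](C)(O)[C@]2(O)[C@@H](OC(C)=O)[C@H]2[C@@H](C)[C@@H](OC(C)=O)C[C@H](OC(C)=O)[C@]2(C)[C@H]1O
F2 | step 30 | macrocyclic (2R)-2-hydroxy-3-ketone | O=C1C/C(C)=C\[C@@H]2OC(=O)[C@](C)(O)[C@]2(O)[C@@H](OC(C)=O)[C@H]2[C@@H](C)[C@@H](OC(C)=O)C[C@H](OC(C)=O)[C@]2(C)[C@H]1O
F3 | step 26 | 8-(tert-butyldimethylsilyloxy)-17-oxo lactone | CC(C)(C)[Si](c1ccccc1)(c1ccccc1)OCC/C(C)=C\[C@@H]2OC(=O)C(=O)[C@]2(O[Si](C)(C)C(C)(C)C)[C@@H](OC(C)=O)[C@H]3[C@@H](C)[C@@H](OC(C)=O)C[C@H](OC(C)=O)[C@]3(C)CO[Si](C)(C)C(C)(C)C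
F4 | step 26 | 8-(tert-butyldimethylsilyloxy)-17-hydroxy-17-methyl lactone | CC(C)(C)[Si](c1ccccc1)(c1ccccc1)OCC/C(C)=C\[C@@H]2OC(=O)[C@](C)(O)[C@]2(O[Si](C)(C)C(C)(C)C)[C@@H](OC(C)=O)[C@H]3[C@@H](C)[C@@H](OC(C)=O)C[C@H](OC(C)=O)[C@]3(C)CO[Si](C)(C)C(C)(C)C
F5 | step 19 | RAMP or SAMP hydrazone of methyl pyruvate (one enantiomer; the SMILES of F5 and F6 omit the configuration of the auxiliary) | COCC1CCCN1N=C(C)C(=O)OC
F6 | step 19 | γ-hydroxy hydrazone aldol adduct of F5 and 23 | CC(C)(C)[Si](c1ccccc1)(c1ccccc1)OCC/C(C)=C\[C@@H](CC(=NN2CCCC2COC)C(=O)OC)O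
F7 | step 22 | (S)-3-(tert-butyldimethylsilyloxy)-5-[(Z)-4-(tert-butyldiphenylsilyloxy)-2-methylbut-1-enyl]furan-2(5H)-one | CC(C)(C)[Si](c1ccccc1)(c1ccccc1)OCC/C(C)=C\[C@@H]2OC(=O)C(O[Si](C)(C)C(C)(C)C)=C2
F8 | step 22 | 4-(hydroxyalkyl)-3-hydroxybutenolide aldol adduct (C9 epimers) | CC(C)(C)[Si](c1ccccc1)(c1ccccc1)OCC/C(C)=C\[C@@H]2OC(=O)C(O)=C2C(O)[C@H]3[C@@H](C)[C@@H](OC(C)=O)C[C@H](OC(C)=O)[C@]3(C)CO[Si](C)(C)C(C)(C)C
F9 | step 4 | ent-7 | c1ccccc1COC[C@@H]2CC(O[Si](C)(C)C)=C[C@@H](OCc3ccc(OC)cc3)[C@@]2(C)C=O
F10 | step 4 | ent-9 | c1ccccc1COC[C@@H]2CC(=O)C[C@@H](OCc3ccc(OC)cc3)[C@@]2(C)CO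
F11 | step 4 | acetate of ent-9 | c1ccccc1COC[C@@H]2CC(=O)C[C@@H](OCc3ccc(OC)cc3)[C@@]2(C)COC(C)=O
A1 | alternative 1 | seco-diene for ring-closing metathesis at C5=C6 | C=C[C@@H]1OC(=O)[C@](C)(O)[C@]1(O)[C@@H](OC(C)=O)[C@H]2[C@@H](C)[C@@H](OC(C)=O)C[C@H](OC(C)=O)[C@]2(C)[C@@H](OC(C)=O)[C@H](CC(C)=C)OC(=O)CCC
A2 | alternative 2 | keto aldehyde for C8–C9 pinacol coupling | O=C[C@H]1[C@@H](C)[C@@H](OC(C)=O)C[C@H](OC(C)=O)[C@]1(C)[C@@H](OC(C)=O)[C@H](C/C(C)=C\[C@@H]2OC(=O)[C@](C)(O)C2=O)OC(=O)CCC
A3 | alternative 2 | 9-hydroxy macrocycle (9-deacetyl target) | CCCC(=O)O[C@H]1C/C(C)=C\[C@@H]2OC(=O)[C@](C)(O)[C@]2(O)[C@@H](O)[C@H]2[C@@H](C)[C@@H](OC(C)=O)C[C@H](OC(C)=O)[C@]2(C)[C@H]1OC(C)=O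
A4 | alternative 3 | silylated protected cyanohydrin allylic chloride | ClC/C(C)=C\[C@@H]1OC(=O)[C@](C)(O[Si](C)(C)C)[C@]1(O[Si](C)(C)C)[C@@H](O[Si](CC)(CC)CC)[C@H]2[C@@H](C)[C@@H](O[Si](CC)(CC)CC)C[C@H](O[Si](CC)(CC)CC)[C@]2(C)[C@@H](OCOC)C(C#N)OC(C)OCC
A5 | alternative 3 | macrocyclic C3 ketone | O=C1C/C(C)=C\[C@@H]2OC(=O)[C@](C)(O[Si](C)(C)C)[C@]2(O[Si](C)(C)C)[C@@H](O[Si](CC)(CC)CC)[C@H]2[C@@H](C)[C@@H](O[Si](CC)(CC)CC)C[C@H](O[Si](CC)(CC)CC)[C@]2(C)[C@H]1OCOC
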